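Assumption: (2S)-liquiritigenin is bought as the enantiopure licorice isolate, with ee checked by chiral HPLC on receipt.

## Retrosynthetic overview

1. Target **1** ⇒ cut the last aryl–prenyl bond (C6–CH2) to a radical pair: the 7-phenolate of 8,3′-diprenylflavanone **2** plus N-prenylpyridinium salt **3**, joined under visible light.
2. **2** ⇒ double retro-[3,3] (aromatic Claisen) at C8–C and C3′–C: 7,4′-bis(1,1-dimethylallyl) ether **4**.
3. **4** ⇒ two ArO–C(tert) bonds: (2S)-liquiritigenin **5** + tert-prenyl carbonate **6** (Pd allylic etherification). **6** ⇐ 2-methylbut-3-en-2-ol **7** + Boc2O **8**; **3** ⇐ prenylamine **9** + 2,4,6-triphenylpyrylium tetrafluoroborate **10**.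
4. Ring order: no ring is built. The chromanone (A/C) ring, the B ring and the single C2 stereocentre are bought intact in **5**, and C2 is never touched.

## Route

**Step 1**
Reactants: **7** 2-methylbut-3-en-2-ol; **8** di-tert-butyl dicarbonate
Product: **6** tert-butyl (2-methylbut-3-en-2-yl) carbonate
Conditions: n-BuLi (1.05 equiv), THF, −78 → 0 °C; then **8** (1.1 equiv), 0 °C → rt
Reagents that add atoms: Boc2O (**8**), CC(C)(C)OC(=O)OC(=O)OC(C)(C)C
Why: Alkoxycarbonylation of the lithium tertiary alkoxide with Boc2O is the standard preparation of tertiary allylic tert-butyl carbonates.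

**Step 2**
Reactants: **5** (2S)-liquiritigenin [(2S)-7-hydroxy-2-(4-hydroxyphenyl)chroman-4-one]; **6** (2.3 equiv)
Product: **4** (2S)-7-[(2-methylbut-3-en-2-yl)oxy]-2-{4-[(2-methylbut-3-en-2-yl)oxy]phenyl}chroman-4-one
Conditions: Pd(PPh3)4 (5 mol %), THF, 4 Å MS, 0 °C, Ar; quench at full conversion
Reagents that add atoms: carbonate **6**, C=CC(C)(C)OC(=O)OC(C)(C)C (delivers two 1,1-dimethylallyl groups; CO2 and t-BuOH are lost)
Why: Decarboxylative Pd-catalysed allylic etherification (Tsuji–Trost): the tert-butoxide released is consumed deprotonating each phenol, and the phenoxide attacks the substituted terminus of the π-(1,1-dimethylallyl)Pd cation under kinetic control; no free strong base builds up to enolise C3, so C2 stays S.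

**Step 3**
Reactants: **4**
Product: **2** (2S)-7-hydroxy-2-[4-hydroxy-3-(3-methylbut-2-en-1-yl)phenyl]-8-(3-methylbut-2-en-1-yl)chroman-4-one
Conditions: Eu(fod)3 (10 mol %), PhCl, 80 °C, Ar; silica chromatography
Reagents that add atoms: none
Why: Two concerted aromatic Claisen [3,3] rearrangements convert each ArO–CMe2CH=CH2 into an ortho CH2CH=CMe2 group, one prenyl per oxygen; the B-ring ether has two equivalent ortho carbons (C3′), and the A-ring ether migrates preferentially to C8, the ortho carbon between the two ring oxygens, as is usual for 7-allyloxy chromanones and coumarins; the minor 6-prenyl isomer is removed on the column, and the neutral Lewis-acid conditions cannot epimerise C2.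

**Step 4**
Reactants: **9** 3-methylbut-2-en-1-amine (prenylamine, 1.2 equiv); **10** 2,4,6-triphenylpyrylium tetrafluoroborate
Product: **3** 1-(3-methylbut-2-en-1-yl)-2,4,6-triphenylpyridin-1-ium tetrafluoroborate
Conditions: EtOH, rt → 60 °C, 4 h; precipitate with Et2O
Reagents that add atoms: none (all atoms come from **9** and **10**; water is lost)
Why: Katritzky pyridinium synthesis: the primary amine opens the pyrylium ring and recloses with loss of water.

**Step 5**
Reactants: **2**; **3** (1.5 equiv)
Product: **1** (2S)-7-hydroxy-2-[4-hydroxy-3-(3-methylbut-2-en-1-yl)phenyl]-6,8-bis(3-methylbut-2-en-1-yl)chroman-4-one (target)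
Conditions: Cs2CO3 (0.55 equiv, both basic sites used, about 1.1 equiv base; pre-stir 30 min), DMA (0.05 M), degassed, 10 °C, 456 nm LEDs, ~16 h; aq NH4Cl workup
Reagents that add atoms: pyridinium salt **3**, CC(C)=CC[n+]1c(-c2ccccc2)cc(-c2ccccc2)cc1-c1ccccc1.F[B-](F)(F)F (delivers the prenyl group; 2,4,6-triphenylpyridine is lost)
Why: Proposed new method: acidity-gated EDA-complex C–H prenylation — about one equivalent of base ionises only the vinylogous-acid 7-OH (pKa about 8, against about 10.5 for the 4′-OH); the phenolate/pyridinium contact ion pair should show a visible charge-transfer band that alone absorbs at 456 nm, so the flavanone chromophore is not excited and does not ring-open at C2; light-induced electron transfer gives the 7-aryloxyl radical and a pyridinyl radical that expels the prenyl radical; in-cage recombination at C6, the only H-bearing ortho carbon, through the unhindered CH2 terminus, then dienone-to-phenol tautomerisation, forms the last aryl–prenyl bond; the closest known chemistry is deaminative alkylation with Katritzky pyridinium salts through photoactive EDA complexes, with the C–C coupling mirroring the aryloxyl/allyl radical-pair recombination of the photo-Claisen rearrangement; no new stereocentre is formed and C2 stays S.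

## Compound list

1 | (2S)-7-hydroxy-2-[4-hydroxy-3-(3-methylbut-2-en-1-yl)phenyl]-6,8-bis(3-methylbut-2-en-1-yl)chroman-4-one | CC(C)=CCc1cc([C@@H]2CC(=O)c3cc(CC=C(C)C)c(O)c(CC=C(C)C)c3O2)ccc1O | target

2 | (2S)-7-hydroxy-2-[4-hydroxy-3-(3-methylbut-2-en-1-yl)phenyl]-8-(3-methylbut-2-en-1-yl)chroman-4-one | CC(C)=CCc1cc([C@@H]2CC(=O)c3ccc(O)c(CC=C(C)C)c3O2)ccc1O | intermediate

3 | 1-(3-methylbut-2-en-1-yl)-2,4,6-triphenylpyridin-1-ium tetrafluoroborate | CC(C)=CC[n+]1c(-c2ccccc2)cc(-c2ccccc2)cc1-c1ccccc1.F[B-](F)(F)F | intermediate (reagent)

4 | (2S)-7-[(2-methylbut-3-en-2-yl)oxy]-2-{4-[(2-methylbut-3-en-2-yl)oxy]phenyl}chroman-4-one | C=CC(C)(C)Oc1ccc([C@@H]2CC(=O)c3ccc(OC(C)(C)C=C)cc3O2)cc1 | intermediate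

5 | (2S)-liquiritigenin, (2S)-7-hydroxy-2-(4-hydroxyphenyl)chroman-4-one | Oc1ccc([C@@H]2CC(=O)c3ccc(O)cc3O2)cc1 | starting material

6 | tert-butyl (2-methylbut-3-en-2-yl) carbonate | C=CC(C)(C)OC(=O)OC(C)(C)C | intermediate (reagent)

7 | 2-methylbut-3-en-2-ol | C=CC(C)(C)O | starting material

8 | di-tert-butyl dicarbonate | CC(C)(C)OC(=O)OC(=O)OC(C)(C)C | starting material

9 | 3-methylbut-2-en-1-amine | CC(C)=CCN | starting material

10 | 2,4,6-triphenylpyrylium tetrafluoroborate | c1ccc(-c2cc(-c3ccccc3)[o+]c(-c3ccccc3)c2)cc1.F[B-](F)(F)F | starting material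

## Step count and risks

Total steps: 5 (steps 1 and 4 are one-step reagent preparations).
Longest linear sequence: 4 steps (**7** → **6** → **4** → **2** → **1**; steps 1, 2, 3, 5). Counted from the chiral starting material **5** it is 3 steps.

Steps most likely to fail:

1. **Step 5 (proposed new method).** Risks are fast back-electron transfer, dark O-prenylation of the phenolate by **3**, ipso coupling at the already prenylated C8, coupling through the tertiary prenyl terminus, and over-reaction of the product phenolate (limit by stopping near 85% conversion). Fallback (known chemistry): O-tethered delivery — 7-O-selective tert-prenylation of **2** with **6** (1.05 equiv, Pd(PPh3)4; the more acidic 7-OH reacts first), then Eu(fod)3 Claisen rearrangement into C6, the one free ortho carbon. This costs one extra step.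

2. **Step 3.** The A-ring tertiary ether carries a good phenoxide leaving group and may lose isoprene instead of rearranging, the ortho-prenylphenols may cyclise to chromans, and the C8/C6 ratio may be modest. The 6-prenyl by-product would in principle also give **1** under step 5 conditions (prenylation at its free C8), so a poor ratio lowers convenience more than yield. Fallback: switch from the pericyclic to the ion-pair manifold — Mitsunobu bis-O-prenylation of **5** (prenol, PPh3, DIAD) to the linear prenyl ethers, then montmorillonite K10-promoted [1,3]-shift to the ortho-prenylphenols.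

3. **Step 2.** The acidic 7-O ether can re-ionise on Pd and leak to the linear prenyl ether, and any excess tert-butoxide could open the flavanone to the chalcone and racemise C2. Fallback: build the tertiary ethers as 1,1-dimethylpropargyl ethers instead (2-methylbut-3-yn-2-yl trifluoroacetate, cat. CuCl2, DBU limited to one equivalent per OH, MeCN, −5 °C), then Lindlar semi-hydrogenation to **4**. This costs one extra step.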